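The route rests on the observation that the two axial methyl groups of ring A, C19 on C4 and C20 on C10, are 1,3-cis and can be carried as the two CH2 arms of one thiane ring. Ring A is then closed through the C1–C10 bond: the only enolate that a 3,3,5-trisubstituted thian-4-one can form (at C10) displaces a primary iodide tethered to the quaternary C4, giving a 3-thiabicyclo[3.3.1]nonan-9-one whose bridge fixes C10 relative to C4 in the same operation. The precursor is a thian-4-one bearing CO2Me and 3-iodopropyl on C4 (set by asymmetric alkylation) and a 2-chloroallyl handle for ring B on C10. Ring B, the side chain and Raney nickel release of both methyls follow.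

Key step: step 4

Assumption: atom labels C1–C20 in the text follow labdane numbering of the target (β = face of C20); systematic names use their own locants; the target is read from its SMILES as the 4α (equatorial) carboxylic acid with 4β-CH3, 5α-H, 9α-H, 10β-CH3 and 13S, and 18 and the catalysts are taken as purchasable.

Design remarks: (a) C4 is made quaternary before the C10 substituent is introduced, so that the enantioselective alkylation acts on a substrate with no other stereocentre. (b) The cyclization precursor 7 is carried as both C10 epimers, which give the same enolate, and is made immediately before use. (c) C5 and C9 are set by kinetically controlled delivery of hydrogen to the α face after the sulfur bridge is removed, because cis- and trans-fused 4,4,10-trisubstituted decalones are expected to lie close in energy and equilibration cannot be relied on.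

Step 1
Reactants: 1 methyl 4-oxothiane-3-carboxylate; 2 1-chloro-3-iodopropane
Product: 3 methyl (3S)-3-(3-chloropropyl)-4-oxothiane-3-carboxylate
Conditions: 4,4-dibutyl-2,6-bis(3,4,5-trifluorophenyl)-4,5-dihydro-3H-dinaphtho[2,1-c:1′,2′-e]azepinium bromide (2 mol %, the antipode that gives 3S), Cs2CO3, PhMe, −20 → 0 °C
Reagents that add atoms: none
Why: Asymmetric phase-transfer alkylation of a cyclic β-keto ester: the chiral ammonium cation ion-pairs with the enolate of 1 and shields one face, the soft C–I terminus of 2 (far more reactive than C–Cl) is attacked on carbon, and the quaternary C4 should be set as S on a substrate that has no other stereocentre.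

Step 2
Reactants: 3 methyl (3S)-3-(3-chloropropyl)-4-oxothiane-3-carboxylate; 4 2,3-dichloropropene
Product: 6 methyl (3S)-5-(2-chloroprop-2-en-1-yl)-3-(3-chloropropyl)-4-oxothiane-3-carboxylate (both C5 epimers), via lithium enolate 5 (not isolated)
Conditions: LiN(i-Pr)2, THF, −78 °C; then 4, n-Bu4NI (10 mol %), DMPU, −78 → −30 °C
Reagents that add atoms: none
Why: Kinetic ketone enolate alkylation (SN2 at the allylic chloride, iodide-catalysed): with C4 quaternary the future C10 is the only enolizable carbon, the vinylic chloride and the primary alkyl chloride are inert at this temperature, and the configuration created at C10 does not matter because step 4 erases it.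

Step 3
Reactants: 6 methyl (3S)-5-(2-chloroprop-2-en-1-yl)-3-(3-chloropropyl)-4-oxothiane-3-carboxylate (both C5 epimers)
Product: 7 methyl (3S)-5-(2-chloroprop-2-en-1-yl)-3-(3-iodopropyl)-4-oxothiane-3-carboxylate (both C5 epimers)
Conditions: NaI, acetone, reflux
Reagents that add atoms: sodium iodide [Na+].[I-]
Why: Finkelstein exchange driven by precipitation of NaCl converts only the primary alkyl chloride (the vinylic chloride cannot undergo SN2), and the crude iodide is used at once because a ring sulfide and a primary iodide in one molecule can slowly close to a sulfonium salt.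

Step 4
Reactants: 7 methyl (3S)-5-(2-chloroprop-2-en-1-yl)-3-(3-iodopropyl)-4-oxothiane-3-carboxylate (both C5 epimers)
Product: 9 methyl (1S,5S)-5-(2-chloroprop-2-en-1-yl)-9-oxo-3-thiabicyclo[3.3.1]nonane-1-carboxylate, via potassium enolate 8 (not isolated)
Conditions: KOt-Bu (1.05 equiv), t-BuOH/THF, 0 → 25 °C, 0.01 M
Reagents that add atoms: none
Why: KOt-Bu removes the only α-proton of 7 (C10–H; C4 is quaternary), and the carbon of potassium enolate 8 displaces the primary iodide in an intramolecular SN2 reaction that forms the C1–C10 bond. The closest known reaction type is the α,α′-annulation in which a cyclic β-keto ester or a 2-(3-halopropyl)cycloalkanone is closed to a bicyclo[3.3.1]nonan-9-one by enolate alkylation. Ring A closes in the 6-(enolendo)-exo-tet mode, which is stereoelectronically allowed. The new C10 stereocentre is controlled by C4: a three-carbon tether anchored on C4 can reach C10 only across one face of the thianone, so the bicycle can form only with the two CH2–S arms (C19 and C20) cis and diaxial on ring A and the ester equatorial, and both C10 epimers of 7 should give the same (1S,5S) product. The step needs C- over O-alkylation and substitution over E2 or β-elimination of thiolate from the enolate; these are favoured by the soft, unhindered primary iodide and by the axial tether on the fully substituted C4, which holds C1 over the π face at C10, assisted by the potassium counter-ion in hydrogen-bonding t-BuOH.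

Step 5
Reactants: 9 methyl (1S,5S)-5-(2-chloroprop-2-en-1-yl)-9-oxo-3-thiabicyclo[3.3.1]nonane-1-carboxylate
Product: 10 methyl (1S,5S)-5-(2-chloroprop-2-en-1-yl)-9-(methoxymethylidene)-3-thiabicyclo[3.3.1]nonane-1-carboxylate (E/Z mixture)
Conditions: MeOCH2PPh3Cl, KN(SiMe3)2, THF, 0 °C; then 9, 0 → 50 °C
Reagents that add atoms: (methoxymethyl)triphenylphosphonium chloride COC[P+](c1ccccc1)(c1ccccc1)c1ccccc1.[Cl-]
Why: Wittig methoxymethylenation: ketone 9 has no α-hydrogen, so the basic ylide cannot enolize it, and because the two flanking quaternary carbons are tied back in the bicycle the carbonyl is far more accessible than in an open 2,2,6,6-tetrasubstituted cyclohexanone, which is why C6 is attached before the sulfur bridge is removed; both enol ether isomers lead to the same aldehyde.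

Step 6
Reactants: 10 methyl (1S,5S)-5-(2-chloroprop-2-en-1-yl)-9-(methoxymethylidene)-3-thiabicyclo[3.3.1]nonane-1-carboxylate (E/Z mixture)
Product: 11 methyl (1S,5S)-9-formyl-5-(2-oxopropyl)-3-thiabicyclo[3.3.1]nonane-1-carboxylate (both C9 epimers)
Conditions: conc. H2SO4, 0 °C; then ice/H2O
Reagents that add atoms: water O
Why: Acid hydrolysis of the 2-chloroallyl group to an acetonyl group (the unmasking used in the Wichterle annulation) together with hydrolysis of the enol ether to the aldehyde on aqueous quench; the sulfide is only protonated in cold sulfuric acid, the hindered ester should survive, and the C5 configuration formed here is of no consequence.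

Step 7
Reactants: 11 methyl (1S,5S)-9-formyl-5-(2-oxopropyl)-3-thiabicyclo[3.3.1]nonane-1-carboxylate (both C9 epimers)
Product: 13 methyl 8-oxo-19,20-epithio-11,12,13,14,15,16,17-heptanorlabd-6-en-18-oate (both C5 epimers), via aldol 12 (not isolated)
Conditions: NaOMe (cat.), MeOH, 25 → 50 °C
Reagents that add atoms: none
Why: Intramolecular aldol condensation: the methyl-side enolate (C7) of the ketone adds to the C6 aldehyde to close the six-membered ring B (the other possible enolates could only form four-membered rings), E1cB loss of water gives the conjugated enone, and methoxide matches the methyl ester so that no transesterification product can arise.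

Step 8
Reactants: 13 methyl 8-oxo-19,20-epithio-11,12,13,14,15,16,17-heptanorlabd-6-en-18-oate (both C5 epimers)
Product: 14 methyl (1R,4aR,8aRS)-1,4a-dimethyl-6-oxo-1,2,3,4,4a,5,6,8a-octahydronaphthalene-1-carboxylate (both ring-fusion epimers)
Conditions: Raney Ni (W-2, deactivated by refluxing in acetone), acetone, reflux
Reagents that add atoms: none
Why: Raney nickel hydrogenolysis of both C–S bonds turns C19 and C20 into the two axial methyl groups of ring A, and nickel deactivated in acetone is used because it should cleave C–S bonds without saturating the conjugated C6=C7 bond, which is still needed to control C5 and to block C7.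

Step 9
Reactants: 14 methyl (1R,4aR,8aRS)-1,4a-dimethyl-6-oxo-1,2,3,4,4a,5,6,8a-octahydronaphthalene-1-carboxylate (both ring-fusion epimers)
Product: 17 methyl (1R,4aR,8aR)-1,4a-dimethyl-6-oxo-1,2,3,4,4a,5,6,8a-octahydronaphthalene-1-carboxylate (trans-fused; 5α-H), via potassium dienolate 15 (not isolated), via deconjugated enone 16 (not isolated)
Conditions: KOt-Bu (5 equiv), t-BuOH/THF, 25 °C; then 3 M HCl in MeOH/H2O to pH 1, 0 → 25 °C
Reagents that add atoms: none
Why: Base deconjugation and acid reconjugation of an enone through its extended dienol(ate), the isomerization known from steroidal 4-en-3-ones: in dienolate 15 C5 is planar, acidification gives 16, and the acid-catalysed return to conjugation should protonate C5 of the dienol axially from the α face, because the β face is screened by the axial methyl groups on both neighbouring carbons (C4 and C10), so the trans ring fusion (5α-H) is installed under kinetic control.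

Step 10
Reactants: 18 (R)-methyl hydrogen 3-methylglutarate
Product: 19 methyl (R)-5-hydroxy-3-methylpentanoate
Conditions: BH3·SMe2, THF, 0 → 25 °C; MeOH quench
Reagents that add atoms: none
Why: Chemoselective borane reduction: the carboxylic acid is activated as an acyloxyborane and reduced far faster than the methyl ester, and the stereocentre is not involved.

Step 11
Reactants: 19 methyl (R)-5-hydroxy-3-methylpentanoate
Product: 20 methyl (R)-5-(benzyloxy)-3-methylpentanoate
Conditions: BnOC(=NH)CCl3, TfOH (cat.), CH2Cl2/cyclohexane, 0 → 25 °C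
Reagents that add atoms: benzyl 2,2,2-trichloroacetimidate ClC(Cl)(Cl)C(=N)OCc1ccccc1
Why: Benzylation with benzyl trichloroacetimidate under acid catalysis, chosen over a basic Williamson etherification because alkoxide formation would lactonize the δ-hydroxy ester.

Step 12
Reactants: 20 methyl (R)-5-(benzyloxy)-3-methylpentanoate
Product: 21 (R)-5-(benzyloxy)-3-methylpentanal
Conditions: i-Bu2AlH, CH2Cl2, −78 °C; then aq. KNaC4H4O6
Reagents that add atoms: none
Why: Partial reduction of the methyl ester with i-Bu2AlH at −78 °C, where the aluminium hemiacetal survives until work-up and then releases the aldehyde; the stereocentre is β to the carbonyl and cannot epimerize.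

Step 13
Reactants: 17 methyl (1R,4aR,8aR)-1,4a-dimethyl-6-oxo-1,2,3,4,4a,5,6,8a-octahydronaphthalene-1-carboxylate; 21 (R)-5-(benzyloxy)-3-methylpentanal
Product: 23 methyl 15-(benzyloxy)-11-hydroxy-8-oxo-17-norlabd-6-en-18-oate (C9 and C11 epimers; side-chain methyl centre as in 21), via lithium dienolate 22 (not isolated)
Conditions: LiN(i-Pr)2, THF, −78 °C; then 21, −78 °C; AcOH quench
Reagents that add atoms: none
Why: Directed aldol addition: LiN(i-Pr)2 deprotonates the enone kinetically at the α′ carbon C9 (C7 is blocked by the double bond and the γ-proton at C5 is removed far more slowly), and the lithium dienolate should add to aldehyde 21 at −78 °C faster than proton transfer; the new C9 and C11 centres are planarized again in step 14.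

Step 14
Reactants: 23 methyl 15-(benzyloxy)-11-hydroxy-8-oxo-17-norlabd-6-en-18-oate (C9 and C11 epimers)
Product: 25 methyl (13S)-15-(benzyloxy)-8-oxo-17-norlabda-6,9(11)-dien-18-oate (E/Z mixture), via mesylate 24 (not isolated)
Conditions: MsCl, Et3N, CH2Cl2, 0 °C; then DBU, 25 °C
Reagents that add atoms: none
Why: Mesylation of the aldol hydroxyl followed by E1cB elimination with DBU through the C9 enolate gives the exocyclic enone; the double-bond geometry is irrelevant because step 15 saturates it.

Step 15
Reactants: 25 methyl (13S)-15-(benzyloxy)-8-oxo-17-norlabda-6,9(11)-dien-18-oate (E/Z mixture)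
Product: 26 methyl (13S)-15-hydroxy-8-oxo-17-norlabdan-18-oate (4α-CO2Me; 5α-H; 9α-H; 10β-CH3)
Conditions: H2 (1 atm), 10% Pd/C, EtOAc/MeOH, 25 °C
Reagents that add atoms: none
Why: Heterogeneous hydrogenation saturates C6=C7 and C9=C11 and hydrogenolyses the benzyl ether in one operation; hydrogen should be delivered to C9 from the α face, opposite the axial C20 methyl on the adjacent C10, which sets 9α-H and the equatorial β side chain, while the ketone and the ester are inert to Pd/C.

Step 16
Reactants: 26 methyl (13S)-15-hydroxy-8-oxo-17-norlabdan-18-oate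
Product: 27 methyl (13S)-15-hydroxylabd-8(17)-en-18-oate
Conditions: Zn, CH2Br2, TiCl4, THF, 0 → 25 °C; then 26, CH2Cl2, 25 °C
Reagents that add atoms: dibromomethane BrCBr
Why: Takai–Lombardo methylenation: the non-basic zinc–titanium methylene reagent converts the hindered, enolizable C8 ketone into the exocyclic alkene without epimerizing C9 and does not attack the methyl ester or the free alcohol.

Step 17
Reactants: 27 methyl (13S)-15-hydroxylabd-8(17)-en-18-oate
Product: 28 (13S)-15-hydroxylabd-8(17)-en-18-oic acid
Conditions: KOH, HOCH2CH2OH/H2O, 120 °C; then 1 M HCl, 0 °C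
Reagents that add atoms: potassium hydroxide [K+].[OH-]
Why: Saponification of the equatorial but neopentyl-type methyl ester under forcing alkaline conditions, to which the exocyclic alkene and all stereocentres (none of them acidic any longer) are inert.

Step 18
Reactants: 28 (13S)-15-hydroxylabd-8(17)-en-18-oic acid
Product: 29 (13S)-15-acetoxylabd-8(17)-en-18-oic acid (CNP0401865.1)
Conditions: Ac2O, pyridine, DMAP (cat.), CH2Cl2, 0 → 25 °C; then aq. NaHCO3, then 1 M HCl to pH 3
Reagents that add atoms: acetic anhydride CC(=O)OC(C)=O
Why: DMAP-catalysed acetylation of the unhindered primary alcohol; any mixed anhydride formed at the hindered tertiary carboxylic acid is hydrolysed back during the bicarbonate work-up.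

Compound list
1 | methyl 4-oxothiane-3-carboxylate | COC(=O)C1CSCCC1=O | starting material
2 | 1-chloro-3-iodopropane | ClCCCI | starting material
3 | methyl (3S)-3-(3-chloropropyl)-4-oxothiane-3-carboxylate | O=C1CCSC[C@]1(CCCCl)C(=O)OC | intermediate
4 | 2,3-dichloropropene | ClCC(Cl)=C | starting material
5 | lithium enolate of 3 toward the unsubstituted α-carbon (not isolated) | [Li+].[O-]C1=CCSC[C@]1(CCCCl)C(=O)OC | intermediate
6 | methyl (3S)-5-(2-chloroprop-2-en-1-yl)-3-(3-chloropropyl)-4-oxothiane-3-carboxylate (both C5 epimers) | O=C1C(CC(Cl)=C)CSC[C@]1(CCCCl)C(=O)OC | intermediate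
7 | methyl (3S)-5-(2-chloroprop-2-en-1-yl)-3-(3-iodopropyl)-4-oxothiane-3-carboxylate (both C5 epimers) | O=C1C(CC(Cl)=C)CSC[C@]1(CCCI)C(=O)OC | intermediate
8 | potassium enolate of 7 toward the chloroallyl-bearing carbon (not isolated) | [K+].[O-]C1=C(CC(Cl)=C)CSC[C@]1(CCCI)C(=O)OC | intermediate
9 | methyl (1S,5S)-5-(2-chloroprop-2-en-1-yl)-9-oxo-3-thiabicyclo[3.3.1]nonane-1-carboxylate | O=C1[C@@]2(CC(Cl)=C)CCC[C@]1(C(=O)OC)CSC2 | intermediate
10 | methyl (1S,5S)-5-(2-chloroprop-2-en-1-yl)-9-(methoxymethylidene)-3-thiabicyclo[3.3.1]nonane-1-carboxylate (E/Z mixture) | COC=C1[C@@]2(CC(Cl)=C)CCC[C@]1(C(=O)OC)CSC2 | intermediate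
11 | methyl (1S,5S)-9-formyl-5-(2-oxopropyl)-3-thiabicyclo[3.3.1]nonane-1-carboxylate (both C9 epimers) | O=CC1[C@@]2(CC(C)=O)CCC[C@]1(C(=O)OC)CSC2 | intermediate
12 | methyl 6-hydroxy-8-oxo-19,20-epithio-11,12,13,14,15,16,17-heptanorlabdan-18-oate (aldol; C5 and C6 epimers; not isolated) | O=C1CC(O)C2[C@]3(C(=O)OC)CCC[C@@]2(C1)CSC3 | intermediate
13 | methyl 8-oxo-19,20-epithio-11,12,13,14,15,16,17-heptanorlabd-6-en-18-oate (sulfide-bridged enone; both C5 epimers) | O=C1C=CC2[C@]3(C(=O)OC)CCC[C@@]2(C1)CSC3 | intermediate
14 | methyl (1R,4aR,8aRS)-1,4a-dimethyl-6-oxo-1,2,3,4,4a,5,6,8a-octahydronaphthalene-1-carboxylate (both ring-fusion epimers) | O=C1C=CC2[C@](C)(CCC[C@@]2(C)C(=O)OC)C1 | intermediate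
15 | potassium dienolate of 14 (C5=C6–C7=C8–OK; not isolated) | [K+].[O-]C1=CC=C2[C@](C)(CCC[C@@]2(C)C(=O)OC)C1 | intermediate
16 | methyl (1R,4aR)-1,4a-dimethyl-6-oxo-1,2,3,4,4a,5,6,7-octahydronaphthalene-1-carboxylate (deconjugated enone; not isolated) | O=C1CC=C2[C@](C)(CCC[C@@]2(C)C(=O)OC)C1 | intermediate
17 | methyl (1R,4aR,8aR)-1,4a-dimethyl-6-oxo-1,2,3,4,4a,5,6,8a-octahydronaphthalene-1-carboxylate (trans-fused; 5α-H) | O=C1C=C[C@@H]2[C@](C)(CCC[C@@]2(C)C(=O)OC)C1 | intermediate
18 | (R)-methyl hydrogen 3-methylglutarate | COC(=O)C[C@H](C)CC(=O)O | starting material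
19 | methyl (R)-5-hydroxy-3-methylpentanoate | COC(=O)C[C@H](C)CCO | intermediate
20 | methyl (R)-5-(benzyloxy)-3-methylpentanoate | COC(=O)C[C@H](C)CCOCc1ccccc1 | intermediate
21 | (R)-5-(benzyloxy)-3-methylpentanal | O=CC[C@H](C)CCOCc1ccccc1 | intermediate
22 | lithium dienolate of 17 (C8 enolate toward C9, cross-conjugated; not isolated) | [Li+].[O-]C1C=C[C@@H]2[C@](C)(CCC[C@@]2(C)C(=O)OC)C=1 | intermediate
23 | methyl 15-(benzyloxy)-11-hydroxy-8-oxo-17-norlabd-6-en-18-oate (C9 and C11 epimers; side-chain methyl centre as in 21) | O=C1C=C[C@@H]2[C@](C)(CCC[C@@]2(C)C(=O)OC)C1C(O)C[C@H](C)CCOCc1ccccc1 | intermediate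
24 | 11-O-methanesulfonate of 23 (not isolated) | O=C1C=C[C@@H]2[C@](C)(CCC[C@@]2(C)C(=O)OC)C1C(OS(C)(=O)=O)C[C@H](C)CCOCc1ccccc1 | intermediate
25 | methyl (13S)-15-(benzyloxy)-8-oxo-17-norlabda-6,9(11)-dien-18-oate (E/Z mixture) | O=C1C=C[C@@H]2[C@](C)(CCC[C@@]2(C)C(=O)OC)C1=CC[C@H](C)CCOCc1ccccc1 | intermediate
26 | methyl (13S)-15-hydroxy-8-oxo-17-norlabdan-18-oate | O=C1CC[C@@H]2[C@](C)(CCC[C@@]2(C)C(=O)OC)[C@H]1CC[C@H](C)CCO | intermediate
27 | methyl (13S)-15-hydroxylabd-8(17)-en-18-oate | C=C1CC[C@@H]2[C@](C)(CCC[C@@]2(C)C(=O)OC)[C@H]1CC[C@H](C)CCO | intermediate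
28 | (13S)-15-hydroxylabd-8(17)-en-18-oic acid | C=C1CC[C@@H]2[C@](C)(CCC[C@@]2(C)C(=O)O)[C@H]1CC[C@H](C)CCO | intermediate
29 | (13S)-15-acetoxylabd-8(17)-en-18-oic acid (CNP0401865.1) | C=C1CC[C@@H]2[C@](C)(CCC[C@@]2(C)C(=O)O)[C@H]1CC[C@H](C)CCOC(C)=O | target

Total step count: 18. Longest linear sequence: 15 steps (steps 1–9 and 13–18, starting from 1).

Steps most likely to fail

Step 4. The enolate may be alkylated on oxygen instead of carbon, hydrogen iodide may be lost by E2, or the thianone may open by β-elimination of thiolate from the enolate. The fallback replaces the alkylation by an aldol closure, in which the enolate meets a carbonyl electrophile, and then removes the extra oxygen. It sets out from 7: oxidation of the primary iodide with Me3NO in DMSO (Ganem oxidation, which leaves the sulfide alone) would give methyl (3S)-5-(2-chloroprop-2-en-1-yl)-4-oxo-3-(3-oxopropyl)thiane-3-carboxylate F1. Catalytic KOt-Bu in t-BuOH/THF would close it by intramolecular aldol addition of C10 to the aldehyde to methyl 5-(2-chloroprop-2-en-1-yl)-6-hydroxy-9-oxo-3-thiabicyclo[3.3.1]nonane-1-carboxylate F2. 1,1′-Thiocarbonyldiimidazole would convert the alcohol into the O-(imidazol-1-ylthiocarbonyl) derivative of that ketol F3. Barton–McCombie deoxygenation (n-Bu3SnH, AIBN, PhMe, 80 °C; the vinylic chloride and the sulfide do not react with stannyl radicals) comes back to the route at 9.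

Step 1. Enantiofacial discrimination may be insufficient, and alkylation may be slow and partly directed to oxygen, because the electrophile is an unactivated primary iodide and the ester is small. The fallback replaces alkylation by conjugate addition. It sets out from 1: Michael addition to acrolein catalysed by a 6′-hydroxy cinchona alkaloid (bifunctional base and hydrogen-bond catalysis, established for cyclic β-keto esters; CH2Cl2, −25 °C) would give methyl (3S)-4-oxo-3-(3-oxopropyl)thiane-3-carboxylate F4. NaBH(OAc)3 in THF reduces the aldehyde but not the hindered ketone, giving methyl (3S)-3-(3-hydroxypropyl)-4-oxothiane-3-carboxylate F5. An Appel reaction (PPh3, CCl4) converts the alcohol into the chloride and comes back to the route at 3.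

Step 8. The enone double bond may be partly hydrogenated during desulfurization, which would freeze C5 as a mixture and remove the group that blocks C7; with too weak a catalyst, C–S cleavage may instead stay incomplete. The fallback accepts over-reduction and then restores the unsaturation. It sets out from 13: fully active Raney Ni (W-2) in refluxing EtOH would deliberately give the saturated ketone methyl (1R,4aR,8aRS)-1,4a-dimethyl-6-oxodecahydronaphthalene-1-carboxylate F6. Dehydrogenation with 2-iodoxybenzoic acid in DMSO at 70 °C then reintroduces the double bond; only C6=C7 can form because C10 is quaternary, and the route is rejoined at 14.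

Further compounds
F1 | step 4 | methyl (3S)-5-(2-chloroprop-2-en-1-yl)-4-oxo-3-(3-oxopropyl)thiane-3-carboxylate (both C5 epimers) | O=C1C(CC(Cl)=C)CSC[C@]1(CCC=O)C(=O)OC
F2 | step 4 | methyl 5-(2-chloroprop-2-en-1-yl)-6-hydroxy-9-oxo-3-thiabicyclo[3.3.1]nonane-1-carboxylate (bridgeheads as in 9; hydroxyl epimers) | O=C1[C@@]2(CC(Cl)=C)C(O)CC[C@]1(C(=O)OC)CSC2
F3 | step 4 | O-(imidazol-1-ylthiocarbonyl) derivative of F2 | O=C1[C@@]2(CC(Cl)=C)C(OC(=S)n3ccnc3)CC[C@]1(C(=O)OC)CSC2
F4 | step 1 | methyl (3S)-4-oxo-3-(3-oxopropyl)thiane-3-carboxylate | O=C1CCSC[C@]1(CCC=O)C(=O)OC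
F5 | step 1 | methyl (3S)-3-(3-hydroxypropyl)-4-oxothiane-3-carboxylate | O=C1CCSC[C@]1(CCCO)C(=O)OC
F6 | step 8 | methyl (1R,4aR,8aRS)-1,4a-dimethyl-6-oxodecahydronaphthalene-1-carboxylate | O=C1CCC2[C@](C)(CCC[C@@]2(C)C(=O)OC)C1
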